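**Plan**

- The depside ester bond (ring A O4 to the ring B carbonyl on C1') is cut first, giving 3-chloro-4,6-dihydroxy-2,5-dimethylbenzoic acid and methyl 2,4-dihydroxy-3,5,6-trimethylbenzoate.
- Ring B then loses its C3'–Cl bond and its aromatic unsaturation; the resulting dione ester is cut at C1'–C2' (Michael) and C4'–C5' (Dieckmann) to benzyl 3-oxopentanoate and benzyl crotonate.
- The enabling feature is ring B itself: oxygen on C4' and C6', the carboxyl carbon on C1', methyls on C2' and C5', and chlorine on C3'. It maps onto a 3,6-dimethyl-2,4-dioxocyclohexane-1-carboxylate whose single CH2 is C3'.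
- Ring A is traced back to commercial methyl 2,4-dihydroxy-3,6-dimethylbenzoate by cutting the C5 methyl back to a formyl group.
- Forward: ring B is built as a carbocycle (step 3), aromatised and chlorinated (step 4) and unmasked (step 5); ring A is completed on an existing arene (steps 6 and 7); the rings are joined last (step 8).
- The target is achiral; the two centres formed in step 3 (trans, racemic) vanish on aromatisation.

Key step: step 3

Remark: compounds 6, 7 and 8 are handled as racemates or diastereomer mixtures, and 7 is written as one enol tautomer of the 2,4-dione; benzyl esters are used on ring B so that the acid can be freed without base.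

**Route**

Step 1
Reactants: 1 methyl 3-oxopentanoate; 2 benzyl alcohol
Product: 3 benzyl 3-oxopentanoate
Conditions: BnOH (1.1 equiv), DMAP (10 mol %), toluene, reflux, MeOH distilled off
Reagents that add atoms: none
Why: Transesterification of a β-keto ester: DMAP catalysis exchanges the activated methyl ester for the benzyl ester and removal of methanol pulls the equilibrium over, the ketone being untouched.

Step 2
Reactants: 4 crotonic acid, (E)-but-2-enoic acid; 2 benzyl alcohol
Product: 5 benzyl (E)-but-2-enoate
Conditions: TsOH·H2O (5 mol %), toluene, reflux, Dean–Stark trap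
Reagents that add atoms: none
Why: Fischer esterification with azeotropic removal of water is routine for crotonic acid and leaves the E double bond unchanged.

Step 3
Reactants: 3 benzyl 3-oxopentanoate; 5 benzyl (E)-but-2-enoate
Product: 7 benzyl (1S*,6R*)-4-hydroxy-3,6-dimethyl-2-oxocyclohex-3-ene-1-carboxylate (racemic, trans, enol tautomer), via dibenzyl 3-methyl-2-propanoylpentanedioate 6 (not isolated)
Conditions: NaH (1.1 equiv), BnOH (10 mol %), THF, 0 °C → reflux; then 1 M HCl, 0 °C
Reagents that add atoms: none
Why: NaH converts 3 into its stabilised C2 enolate, which adds in a Michael reaction to the β-carbon of 5 (bond C1'–C2' of ring B); proton transfer within adduct 6 then gives the ketone enolate at the propanoyl CH2, which attacks the crotonate-derived ester carbonyl (bond C4'–C5') and expels benzyloxide. The closest known reaction type is the Michael–Claisen (Michael–Dieckmann) synthesis of dihydroresorcinol carboxylates from 3-oxo esters and crotonates. The ring closes in a 6-(enolendo)-exo-trig Dieckmann acylation, the only closure that would not give a four-membered ring, and the released benzyloxide deprotonates the new 1,3-dione, so the sequence is driven to the sodium dionate. C1 and C6 equilibrate through the β-keto ester enol under the basic conditions, so thermodynamic control should place the ester and the C6 methyl trans (both pseudo-equatorial) in racemic form; neither centre survives step 4. The selectivity needed is regiochemical, C2 of the keto ester as Michael donor and the propanoyl methylene as acylation nucleophile, and it is secured by the much higher acidity of the doubly activated C2–H and by ring size; using benzyl esters throughout makes any ester exchange degenerate.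

Step 4
Reactants: 7 benzyl (1S*,6R*)-4-hydroxy-3,6-dimethyl-2-oxocyclohex-3-ene-1-carboxylate
Product: 10 benzyl 3-chloro-4,6-dihydroxy-2,5-dimethylbenzoate, via benzyl 3-chloro-3,6-dimethyl-2,4-dioxocyclohexane-1-carboxylate 8 (not isolated), via benzyl 2,4-dihydroxy-3,6-dimethylbenzoate 9 (not isolated)
Conditions: SO2Cl2 (1.0 equiv), AcOH, rt → 60 °C; then SO2Cl2 (1.05 equiv), rt
Reagents that add atoms: sulfuryl chloride, O=S(=O)(Cl)Cl
Why: Halogenative aromatisation of a dihydroresorcinol carboxylate: the first equivalent chlorinates the enolised dione at C3 to give 8, the HCl formed relays the chlorine to an enolisable α-position from which HCl is lost to give resorcinol 9 after tautomerisation, and the second equivalent chlorinates 9 by electrophilic aromatic substitution at the only unsubstituted ring carbon (C3' of ring B), ortho to one hydroxyl and para to the other.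

Step 5
Reactants: 10 benzyl 3-chloro-4,6-dihydroxy-2,5-dimethylbenzoate
Product: 11 3-chloro-4,6-dihydroxy-2,5-dimethylbenzoic acid
Conditions: H2 (1 atm), 10% Pd/C, EtOAc, rt; filtered and concentrated below 30 °C
Reagents that add atoms: none
Why: Hydrogenolysis of the benzyl ester C–O bond over Pd/C at 1 atm in a neutral, base-free solvent is far faster than hydrodechlorination of an electron-rich aryl chloride, so the acid should form with the chlorine retained.

Step 6
Reactants: 12 methyl 2,4-dihydroxy-3,6-dimethylbenzoate
Product: 14 methyl 3-formyl-4,6-dihydroxy-2,5-dimethylbenzoate, via methyl 3-[chloro(methoxy)methyl]-4,6-dihydroxy-2,5-dimethylbenzoate 13 (not isolated)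
Conditions: Cl2CHOMe (1.5 equiv), TiCl4 (3 equiv), CH2Cl2, 0 °C → rt; then 1 M HCl
Reagents that add atoms: dichloromethyl methyl ether, COC(Cl)Cl; water, O
Why: Rieche formylation: TiCl4 binds the C4 phenoxide and delivers the chloro(methoxy)methyl cation to the adjacent C5, the only unsubstituted ring carbon, giving α-chloro ether 13, which hydrolyses to the aldehyde on work-up.

Step 7
Reactants: 14 methyl 3-formyl-4,6-dihydroxy-2,5-dimethylbenzoate
Product: 16 methyl 2,4-dihydroxy-3,5,6-trimethylbenzoate, via methyl 4,6-dihydroxy-3-(hydroxymethyl)-2,5-dimethylbenzoate 15 (not isolated)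
Conditions: H2 (3 atm), 10% Pd/C, AcOH, conc. HCl (cat.), rt
Reagents that add atoms: none
Why: Catalytic hydrogenation of the aldehyde to benzylic alcohol 15 followed by acid-assisted benzylic hydrogenolysis, which ortho and para hydroxyl groups accelerate, is the standard conversion of a hydroxybenzaldehyde into a methylphenol and leaves the ester and the ring intact.

Step 8
Reactants: 11 3-chloro-4,6-dihydroxy-2,5-dimethylbenzoic acid; 16 methyl 2,4-dihydroxy-3,5,6-trimethylbenzoate
Product: 18 methyl 4-[(3-chloro-4,6-dihydroxy-2,5-dimethylbenzoyl)oxy]-2-hydroxy-3,5,6-trimethylbenzoate, via 3-chloro-4,6-dihydroxy-2,5-dimethylbenzoic trifluoroacetic anhydride 17 (not isolated)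
Conditions: 16 (2 equiv), (CF3CO)2O (4 equiv), toluene, 0 °C → rt; then aq NaHCO3
Reagents that add atoms: none
Why: Trifluoroacetic anhydride-mediated esterification (mixed-anhydride depside coupling): 11 forms aroyl trifluoroacetate 17, a hindered acyl donor of acylium character that should acylate the C4 hydroxyl of 16, the only phenol not hydrogen-bonded to an ester carbonyl, while the C4 hydroxyl of 11 is deactivated by the ortho chlorine and the para acyl group and is outcompeted by the excess of 16.

**Compound list**

1 | methyl 3-oxopentanoate | CCC(=O)CC(=O)OC | starting material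
2 | benzyl alcohol | OCc1ccccc1 | starting material
3 | benzyl 3-oxopentanoate | CCC(=O)CC(=O)OCc1ccccc1 | intermediate
4 | crotonic acid, (E)-but-2-enoic acid | C/C=C/C(=O)O | starting material
5 | benzyl (E)-but-2-enoate | C/C=C/C(=O)OCc1ccccc1 | intermediate
6 | dibenzyl 3-methyl-2-propanoylpentanedioate (diastereomer mixture, racemic; formed in the flask, not isolated) | CCC(=O)C(C(=O)OCc1ccccc1)C(C)CC(=O)OCc1ccccc1 | intermediate
7 | benzyl (1S*,6R*)-4-hydroxy-3,6-dimethyl-2-oxocyclohex-3-ene-1-carboxylate (racemic, trans, one enantiomer drawn, enol tautomer) | CC1=C(O)C[C@@H](C)[C@H](C(=O)OCc2ccccc2)C1=O | intermediate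
8 | benzyl 3-chloro-3,6-dimethyl-2,4-dioxocyclohexane-1-carboxylate (diastereomer mixture; formed in the flask, not isolated) | O=C1CC(C)C(C(=O)OCc2ccccc2)C(=O)C1(C)Cl | intermediate
9 | benzyl 2,4-dihydroxy-3,6-dimethylbenzoate (formed in the flask, not isolated) | Cc1cc(O)c(C)c(O)c1C(=O)OCc1ccccc1 | intermediate
10 | benzyl 3-chloro-4,6-dihydroxy-2,5-dimethylbenzoate | Cc1c(Cl)c(O)c(C)c(O)c1C(=O)OCc1ccccc1 | intermediate
11 | 3-chloro-4,6-dihydroxy-2,5-dimethylbenzoic acid | Cc1c(Cl)c(O)c(C)c(O)c1C(=O)O | intermediate
12 | methyl 2,4-dihydroxy-3,6-dimethylbenzoate | COC(=O)c1c(C)cc(O)c(C)c1O | starting material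
13 | methyl 3-[chloro(methoxy)methyl]-4,6-dihydroxy-2,5-dimethylbenzoate (formed in the flask, not isolated) | COC(=O)c1c(C)c(C(Cl)OC)c(O)c(C)c1O | intermediate
14 | methyl 3-formyl-4,6-dihydroxy-2,5-dimethylbenzoate | COC(=O)c1c(C)c(C=O)c(O)c(C)c1O | intermediate
15 | methyl 4,6-dihydroxy-3-(hydroxymethyl)-2,5-dimethylbenzoate (formed in the flask, not isolated) | COC(=O)c1c(C)c(CO)c(O)c(C)c1O | intermediate
16 | methyl 2,4-dihydroxy-3,5,6-trimethylbenzoate | COC(=O)c1c(C)c(C)c(O)c(C)c1O | intermediate
17 | 3-chloro-4,6-dihydroxy-2,5-dimethylbenzoic trifluoroacetic anhydride (formed in the flask, not isolated) | Cc1c(Cl)c(O)c(C)c(O)c1C(=O)OC(=O)C(F)(F)F | intermediate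
18 | methyl 4-[(3-chloro-4,6-dihydroxy-2,5-dimethylbenzoyl)oxy]-2-hydroxy-3,5,6-trimethylbenzoate | COC(=O)c1c(C)c(C)c(OC(=O)c2c(C)c(Cl)c(O)c(C)c2O)c(C)c1O | target

**Count and risks**

Total step count: 8. Longest linear sequence: 5 steps (1, 3, 4, 5, 8); the ring A branch (steps 6 and 7) joins at step 8.

Steps most likely to fail:

1. Step 4. The chlorine may stay locked on the quaternary C3 of the dione, so that HCl is not lost, or ipso attack on the fully substituted resorcinol may lead to over-chlorination.
   Fallback, setting out from 7: bromine (2 equiv) in AcOH would be used instead, because bromine on a 2-alkyl-1,3-dione shifts readily under HBr. The sequence should run through benzyl 3-bromo-3,6-dimethyl-2,4-dioxocyclohexane-1-carboxylate F1 and resorcinol 9 to benzyl 3-bromo-4,6-dihydroxy-2,5-dimethylbenzoate F2. Hydrogenolysis (H2, 10% Pd/C, NaOAc, EtOAc/MeOH) would remove both the bromine and the benzyl group to give 2,4-dihydroxy-3,6-dimethylbenzoic acid F3. One equivalent of SO2Cl2 in Et2O at 0 °C would then chlorinate its only free ring position, and the route is rejoined at 11.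

2. Step 8. The hydroxy acid may esterify itself, acylation of the doubly ortho-substituted phenol may be too slow, or 11 may decarboxylate in the acidic medium.
   Fallback, setting out from 10: BnBr and K2CO3 in acetone should alkylate only the non-chelated C4 hydroxyl to give benzyl 4-(benzyloxy)-3-chloro-6-hydroxy-2,5-dimethylbenzoate F4. KOH in aqueous DMSO at 90 °C, then acid, would free 4-(benzyloxy)-3-chloro-6-hydroxy-2,5-dimethylbenzoic acid F5. Coupling with 16 under trifluoroacetic anhydride in toluene would pass through 4-(benzyloxy)-3-chloro-6-hydroxy-2,5-dimethylbenzoic trifluoroacetic anhydride F6 to methyl 4-{[4-(benzyloxy)-3-chloro-6-hydroxy-2,5-dimethylbenzoyl]oxy}-2-hydroxy-3,5,6-trimethylbenzoate F7. BCl3 with pentamethylbenzene in CH2Cl2 at −78 °C would remove the benzyl ether without a reductant, and the route is rejoined at 18.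

3. Step 5. The ring chlorine may be lost by hydrodechlorination on palladium, or the β-resorcylic acid may decarboxylate during isolation.
   Fallback, setting out from 10: the reductive cleavage is replaced by Lewis-acid dealkylation. BCl3 in CH2Cl2 at −78 → 0 °C, chelated between the C6 hydroxyl and the ester carbonyl, should break the O–benzyl bond heterolytically, and aqueous work-up gives 11 directly; no new compound arises (F0).

**Further compounds**

F1 | step 4 | benzyl 3-bromo-3,6-dimethyl-2,4-dioxocyclohexane-1-carboxylate | O=C1CC(C)C(C(=O)OCc2ccccc2)C(=O)C1(C)Br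
F2 | step 4 | benzyl 3-bromo-4,6-dihydroxy-2,5-dimethylbenzoate | Cc1c(Br)c(O)c(C)c(O)c1C(=O)OCc1ccccc1
F3 | step 4 | 2,4-dihydroxy-3,6-dimethylbenzoic acid | Cc1cc(O)c(C)c(O)c1C(=O)O
F4 | step 8 | benzyl 4-(benzyloxy)-3-chloro-6-hydroxy-2,5-dimethylbenzoate | Cc1c(Cl)c(OCc2ccccc2)c(C)c(O)c1C(=O)OCc1ccccc1
F5 | step 8 | 4-(benzyloxy)-3-chloro-6-hydroxy-2,5-dimethylbenzoic acid | Cc1c(Cl)c(OCc2ccccc2)c(C)c(O)c1C(=O)O
F6 | step 8 | 4-(benzyloxy)-3-chloro-6-hydroxy-2,5-dimethylbenzoic trifluoroacetic anhydride | Cc1c(Cl)c(OCc2ccccc2)c(C)c(O)c1C(=O)OC(=O)C(F)(F)F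
F7 | step 8 | methyl 4-{[4-(benzyloxy)-3-chloro-6-hydroxy-2,5-dimethylbenzoyl]oxy}-2-hydroxy-3,5,6-trimethylbenzoate | COC(=O)c1c(C)c(C)c(OC(=O)c2c(C)c(Cl)c(OCc3ccccc3)c(C)c2O)c(C)c1O
F0 | step 5 | none | none
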